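Everything rests on cutting the lower pyran ring at C3(l)–C4(l) and O1(l)–C2(l). The key step, an enantioselective inverse-demand hetero-Diels–Alder reaction of an ortho-quinone methide oxocarbenium ion with a Z-enol acetate, exploits the all-cis array C2(l)-aryl, C3(l)-OH, C4(l)-OH of the lower ring C: it maps onto a Z-alkene, the phenol oxygen O1(l) and the formyl carbon ortho to it on the lower ring A. One operation closes that ring, forms two bonds and sets three stereocentres. The precursor is the dimethyl acetal of a 3,4-bis(benzyloxy)salicylaldehyde that already carries the enantiopure 2,4-trans upper flavan at C6(l).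

Key step: step 13

Remark: the sense of induction of the chiral catalyst in step 5 is assumed by analogy; the enantiomer named is the one expected to give the drawn configuration, and its antipode would be taken if the sense proved opposite. In step 13 the sense is to be established on the first run.

Abbreviations: (u) and (l) label atoms of the upper flavan and of the lower flavan-3,4-diol unit; Bn = benzyl; Fl = (2S,4R)-7,8-bis(benzyloxy)-2-[4-(benzyloxy)phenyl]chroman-4-yl. The CIP label at C4(u) is R in all benzylated intermediates and S in the free target; the spatial arrangement is the same throughout.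

Step 1
Reactants: 1 pyrogallol
Product: 2 1,2,3-tris(benzyloxy)benzene
Conditions: BnBr (3.3 equiv), K2CO3, DMF, 60 °C, N2
Reagents that add atoms: benzyl bromide, BrCc1ccccc1
Why: Williamson etherification of all three phenols, run under nitrogen because pyrogallol oxidises in basic solution; no stereocentre is involved.

Step 2
Reactants: 2 1,2,3-tris(benzyloxy)benzene
Product: 3 1,5-dibromo-2,3,4-tris(benzyloxy)benzene
Conditions: NBS (2.1 equiv), MeCN, 0 °C to rt, dark
Reagents that add atoms: N-bromosuccinimide, O=C1CCC(=O)N1Br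
Why: Electrophilic aromatic bromination should go twice to the two equivalent positions that are ortho to one outer benzyloxy group and para to the other, so the symmetry of 2 allows only one dibromide.

Step 3
Reactants: 3 1,5-dibromo-2,3,4-tris(benzyloxy)benzene
Product: 5 [2,3,4-tris(benzyloxy)-5-bromophenyl]boronic acid, via aryllithium 4 (not isolated)
Conditions: n-BuLi (1.0 equiv), B(Oi-Pr)3, THF, −78 °C; then aq. HCl
Reagents that add atoms: triisopropyl borate, CC(C)OB(OC(C)C)OC(C)C; water, O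
Why: Bromine–lithium exchange at one of two equivalent C–Br bonds with in situ borate trapping and hydrolysis (aryllithium borylation) should give a single boronic acid that keeps the second bromine as the later formyl handle.

Step 4
Reactants: 6 daphnetin
Product: 7 7,8-bis(benzyloxy)-2H-chromen-2-one
Conditions: BnBr (2.2 equiv), K2CO3, DMF, 50 °C
Reagents that add atoms: benzyl bromide, BrCc1ccccc1
Why: Williamson etherification of the two phenols; the coumarin lactone should tolerate anhydrous carbonate.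

Step 5
Reactants: 7 7,8-bis(benzyloxy)-2H-chromen-2-one; 5 [2,3,4-tris(benzyloxy)-5-bromophenyl]boronic acid
Product: 8 (4R)-7,8-bis(benzyloxy)-4-[2,3,4-tris(benzyloxy)-5-bromophenyl]chroman-2-one
Conditions: Rh(acac)(C2H4)2 (3 mol%), (S)-Segphos (3.3 mol%), 5 (3 equiv), dioxane/H2O 10:1, 60 °C
Reagents that add atoms: none
Why: Hayashi–Miyaura asymmetric 1,4-addition of an arylboronic acid to a coumarin, in which the Segphos-bound aryl–rhodium species should add to one face of C4 and so set C4(u), while the aryl bromide is inert to monovalent rhodium.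

Step 6
Reactants: 8 (4R)-7,8-bis(benzyloxy)-4-[2,3,4-tris(benzyloxy)-5-bromophenyl]chroman-2-one
Product: 9 (4R)-7,8-bis(benzyloxy)-4-[2,3,4-tris(benzyloxy)-5-bromophenyl]chroman-2-ol (both C2 epimers)
Conditions: i-Bu2AlH (1.1 equiv), CH2Cl2, −78 °C; aq. potassium sodium tartrate
Reagents that add atoms: none
Why: Partial hydride reduction of a lactone to the lactol, whose aluminium hemiacetal is stable at −78 °C until work-up; C4(u) is not touched.

Step 7
Reactants: 9 (4R)-7,8-bis(benzyloxy)-4-[2,3,4-tris(benzyloxy)-5-bromophenyl]chroman-2-ol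
Product: 10 (4R)-7,8-bis(benzyloxy)-2-(phenylsulfonyl)-4-[2,3,4-tris(benzyloxy)-5-bromophenyl]chromane (both C2 epimers)
Conditions: PhSO2H (3 equiv), CaCl2, CH2Cl2, rt
Reagents that add atoms: benzenesulfinic acid, OS(=O)c1ccccc1
Why: Acid-mediated anomeric substitution of the lactol hydroxyl by sulfinate, driven by the drying agent, should give a storable 2-sulfonyl ether whose C2 configuration is irrelevant because it is lost in step 8.

Step 8
Reactants: 10 (4R)-7,8-bis(benzyloxy)-2-(phenylsulfonyl)-4-[2,3,4-tris(benzyloxy)-5-bromophenyl]chromane; 11 1-(benzyloxy)-4-bromobenzene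
Product: 14 (2S,4R)-7,8-bis(benzyloxy)-2-[4-(benzyloxy)phenyl]-4-[2,3,4-tris(benzyloxy)-5-bromophenyl]chromane (2,4-trans), via Grignard reagent 12 (not isolated), via diarylzinc 13 (not isolated)
Conditions: 11, Mg, THF; ZnBr2 (0.5 equiv per Grignard), rt; then 10, THF, rt; aq. NH4Cl
Reagents that add atoms: none
Why: Substitution of an anomeric sulfone by an arylzinc reagent through the chroman-2-yl oxocarbenium ion, in which the nucleophile should enter along the axial trajectory on the face away from the C4 aryl group (the syn path would be 1,3-diaxial) and so set C2(u) trans to C4(u).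

Step 9
Reactants: 14 (2S,4R)-7,8-bis(benzyloxy)-2-[4-(benzyloxy)phenyl]-4-[2,3,4-tris(benzyloxy)-5-bromophenyl]chromane
Product: 16 2,3,4-tris(benzyloxy)-5-Fl-benzaldehyde, via aryllithium 15 (not isolated)
Conditions: n-BuLi (1.05 equiv), THF, −78 °C; DMF; aq. NH4Cl
Reagents that add atoms: N,N-dimethylformamide, CN(C)C=O
Why: Bromine–lithium exchange followed by Bouveault formylation with DMF puts the formyl carbon, the future C4(l), exactly where the bromine stood, and at −78 °C exchange should outrun any deprotonation of the flavan.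

Step 10
Reactants: 16 2,3,4-tris(benzyloxy)-5-Fl-benzaldehyde
Product: 17 3,4-bis(benzyloxy)-5-Fl-2-hydroxybenzaldehyde
Conditions: MgBr2·OEt2 (1.5 equiv), toluene/Et2O, rt to 40 °C; aq. NH4Cl
Reagents that add atoms: none
Why: Chelation-controlled ortho-debenzylation, in which magnesium bound between the formyl oxygen and the neighbouring benzyloxy oxygen activates only that ether for cleavage by bromide, should free the one phenol that becomes O1(l).

Step 11
Reactants: 17 3,4-bis(benzyloxy)-5-Fl-2-hydroxybenzaldehyde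
Product: 18 2,3-bis(benzyloxy)-6-(dimethoxymethyl)-4-Fl-phenol
Conditions: HC(OMe)3 (5 equiv), MeOH, PPTS (5 mol%), rt; Et3N quench, basic alumina plug
Reagents that add atoms: trimethyl orthoformate, COC(OC)OC; methanol, CO
Why: Acid-catalysed acetalisation with the orthoformate as water scavenger; the product ionises easily and is therefore kept basic and used directly.

Step 12
Reactants: 19 1-(benzyloxy)-4-ethynylbenzene
Product: 20 (Z)-2-[4-(benzyloxy)phenyl]ethenyl acetate
Conditions: AcOH (1.2 equiv), Ru(2-methylallyl)2(dppb) (1 mol%), toluene, 45 °C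
Reagents that add atoms: acetic acid, CC(=O)O
Why: Ruthenium-catalysed anti-Markovnikov hydro-acyloxylation of a terminal alkyne through a vinylidene complex, a reaction that delivers the Z-enol ester.

Step 13
Reactants: 18 2,3-bis(benzyloxy)-6-(dimethoxymethyl)-4-Fl-phenol; 20 (Z)-2-[4-(benzyloxy)phenyl]ethenyl acetate
Product: 22 (2R,3R,4R)-7,8-bis(benzyloxy)-2-[4-(benzyloxy)phenyl]-6-Fl-4-methoxychroman-3-yl acetate (all-cis lower ring), via oxocarbenium ion 21 (not isolated)
Conditions: 3,3′-bis(2,4,6-triisopropylphenyl)-BINOL N-triflyl phosphoramide (10 mol%; enantiomer chosen for the (2R,3R,4R) product), 20 (2 equiv), 5 Å MS, toluene, −60 °C; Et3N quench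
Reagents that add atoms: none
Why: Proposed new method: the chiral Brønsted acid expels methanol from acetal 18 to give the O-methyl oxocarbenium ion 21, a protonated ortho-quinone methide held in a contact ion pair through its phenolic OH, and the Z-alkene 20 attacks it with its acetoxy-bearing carbon (C3(l)–C4(l) bond) because the 4-benzyloxyphenyl group carries the developing charge, after which the phenol oxygen collapses onto that benzylic carbon (O1(l)–C2(l) bond). The closest known reaction type is the acid-promoted [4+2] addition of salicylaldehyde-acetal-derived oxocarbenium ions to styrenes, which gives cis-2-aryl-4-alkoxychromans, together with chiral-phosphate ion-pair control of ortho-quinone methide cycloadditions; an enol ester partner and an enantioselective version on this acetal class go beyond both. The lower pyran ring is closed by an asynchronous inverse-electron-demand hetero-Diels–Alder [4+2] closure with O1(l)–C8a(l)–C4a(l)–C4(l) as the heterodiene. C2(l) and C3(l) should come out cis because the Z geometry is transferred suprafacially, C4(l) should be cis to the aryl group through its endo orientation over the heterodiene, and the absolute configuration of all three centres should be set by the chiral phosphoramide anion, the upper-flavan centres being too remote to interfere. The step needs regioselectivity (secured by the single ortho-hydroxy acetal and by aryl over acetoxy cation stabilisation) and ring closure faster than C2(l)–C3(l) rotation or acetoxy participation (favoured by low temperature, a non-polar solvent and the tight ion pair), while the sieves take up methanol so that the product does not re-ionise. A C4(l) epimer would not matter, because step 14 resets that centre.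

Step 14
Reactants: 22 (2R,3R,4R)-7,8-bis(benzyloxy)-2-[4-(benzyloxy)phenyl]-6-Fl-4-methoxychroman-3-yl acetate
Product: 24 (2R,3R,4R)-7,8-bis(benzyloxy)-2-[4-(benzyloxy)phenyl]-6-Fl-4-hydroxychroman-3-yl acetate, via acetoxonium ion 23 (not isolated)
Conditions: TsOH·H2O (0.2 equiv), THF/H2O 5:1, 0 °C to rt; aq. NaHCO3
Reagents that add atoms: water, O
Why: Solvolysis with neighbouring-group participation, in which the benzylic C4(l) cation (stabilised by O1(l) and the para benzyloxy group) is captured by the 3-acetoxy group as the cis-fused acetoxonium ion 23 and water then opens that ion at its acetal carbon (Woodward-type wet opening), should place the C4(l) oxygen cis to C3(l) whichever C4 epimer entered.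

Step 15
Reactants: 24 (2R,3R,4R)-7,8-bis(benzyloxy)-2-[4-(benzyloxy)phenyl]-6-Fl-4-hydroxychroman-3-yl acetate
Product: 25 (2R,3R,4R)-7,8-bis(benzyloxy)-2-[4-(benzyloxy)phenyl]-6-Fl-chromane-3,4-diol
Conditions: K2CO3 (0.5 equiv), MeOH/THF, rt
Reagents that add atoms: none
Why: Zemplén-type methanolysis of the acetate frees both hydroxyl groups whatever oxygen carries the acetyl group, and no stereocentre is touched.

Step 16
Reactants: 25 (2R,3R,4R)-7,8-bis(benzyloxy)-2-[4-(benzyloxy)phenyl]-6-Fl-chromane-3,4-diol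
Product: 26 (2R,3R,4R)-6-[(2S,4S)-7,8-dihydroxy-2-(4-hydroxyphenyl)chroman-4-yl]-2-(4-hydroxyphenyl)chromane-3,4,7,8-tetrol (CNP0209379.1)
Conditions: H2 (1 atm), Pd(OH)2/C, THF/MeOH, rt, neutral, argon work-up
Reagents that add atoms: none
Why: Hydrogenolysis of the six primary benzyl ethers should be faster under neutral conditions than cleavage of the ring C–O bonds or of the secondary C4(l)–OH, so all five stereocentres should survive.

Compound list

1 | pyrogallol (benzene-1,2,3-triol) | Oc1cccc(O)c1O | starting material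
2 | 1,2,3-tris(benzyloxy)benzene | C(Oc1cccc(OCc2ccccc2)c1OCc3ccccc3)c4ccccc4 | intermediate
3 | 1,5-dibromo-2,3,4-tris(benzyloxy)benzene | Brc1cc(Br)c(OCc2ccccc2)c(OCc3ccccc3)c1OCc4ccccc4 | intermediate
4 | [2,3,4-tris(benzyloxy)-5-bromophenyl]lithium (not isolated) | [Li]c1cc(Br)c(OCc2ccccc2)c(OCc3ccccc3)c1OCc4ccccc4 | intermediate
5 | [2,3,4-tris(benzyloxy)-5-bromophenyl]boronic acid | OB(O)c1cc(Br)c(OCc2ccccc2)c(OCc3ccccc3)c1OCc4ccccc4 | intermediate
6 | daphnetin (7,8-dihydroxy-2H-chromen-2-one) | O=c1ccc2ccc(O)c(O)c2o1 | starting material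
7 | 7,8-bis(benzyloxy)-2H-chromen-2-one | O=c1ccc2ccc(OCc3ccccc3)c(OCc4ccccc4)c2o1 | intermediate
8 | (4R)-7,8-bis(benzyloxy)-4-[2,3,4-tris(benzyloxy)-5-bromophenyl]chroman-2-one | O=C1C[C@@H](c2cc(Br)c(OCc3ccccc3)c(OCc3ccccc3)c2OCc3ccccc3)c4ccc(OCc3ccccc3)c(OCc3ccccc3)c4O1 | intermediate
9 | (4R)-7,8-bis(benzyloxy)-4-[2,3,4-tris(benzyloxy)-5-bromophenyl]chroman-2-ol, both C2 epimers | OC1C[C@@H](c2cc(Br)c(OCc3ccccc3)c(OCc3ccccc3)c2OCc3ccccc3)c4ccc(OCc3ccccc3)c(OCc3ccccc3)c4O1 | intermediate
10 | (4R)-7,8-bis(benzyloxy)-2-(phenylsulfonyl)-4-[2,3,4-tris(benzyloxy)-5-bromophenyl]chromane, both C2 epimers | O=S(=O)(c6ccccc6)C1C[C@@H](c2cc(Br)c(OCc3ccccc3)c(OCc3ccccc3)c2OCc3ccccc3)c4ccc(OCc3ccccc3)c(OCc3ccccc3)c4O1 | intermediate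
11 | 1-(benzyloxy)-4-bromobenzene | Brc1ccc(OCc2ccccc2)cc1 | starting material
12 | [4-(benzyloxy)phenyl]magnesium bromide (not isolated) | Br[Mg]c1ccc(OCc2ccccc2)cc1 | intermediate
13 | bis[4-(benzyloxy)phenyl]zinc (not isolated) | c1ccc(COc2ccc([Zn]c3ccc(OCc4ccccc4)cc3)cc2)cc1 | intermediate
14 | (2S,4R)-7,8-bis(benzyloxy)-2-[4-(benzyloxy)phenyl]-4-[2,3,4-tris(benzyloxy)-5-bromophenyl]chromane, 2,4-trans | c5ccccc5COc1ccc([C@@H]2C[C@@H](c3cc(Br)c(OCc5ccccc5)c(OCc5ccccc5)c3OCc5ccccc5)c3ccc(OCc5ccccc5)c(OCc5ccccc5)c3O2)cc1 | intermediate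
15 | aryllithium from 14, lithium in place of bromine (not isolated) | c5ccccc5COc1ccc([C@@H]2C[C@@H](c3cc([Li])c(OCc5ccccc5)c(OCc5ccccc5)c3OCc5ccccc5)c3ccc(OCc5ccccc5)c(OCc5ccccc5)c3O2)cc1 | intermediate
16 | 2,3,4-tris(benzyloxy)-5-{(2S,4R)-7,8-bis(benzyloxy)-2-[4-(benzyloxy)phenyl]chroman-4-yl}benzaldehyde | c5ccccc5COc1ccc([C@@H]2C[C@@H](c3cc(C=O)c(OCc5ccccc5)c(OCc5ccccc5)c3OCc5ccccc5)c3ccc(OCc5ccccc5)c(OCc5ccccc5)c3O2)cc1 | intermediate
17 | 3,4-bis(benzyloxy)-5-{(2S,4R)-7,8-bis(benzyloxy)-2-[4-(benzyloxy)phenyl]chroman-4-yl}-2-hydroxybenzaldehyde | c5ccccc5COc1ccc([C@@H]2C[C@@H](c3cc(C=O)c(O)c(OCc5ccccc5)c3OCc5ccccc5)c3ccc(OCc5ccccc5)c(OCc5ccccc5)c3O2)cc1 | intermediate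
18 | 2,3-bis(benzyloxy)-4-{(2S,4R)-7,8-bis(benzyloxy)-2-[4-(benzyloxy)phenyl]chroman-4-yl}-6-(dimethoxymethyl)phenol (key-step precursor) | c5ccccc5COc1ccc([C@@H]2C[C@@H](c3cc(C(OC)OC)c(O)c(OCc5ccccc5)c3OCc5ccccc5)c3ccc(OCc5ccccc5)c(OCc5ccccc5)c3O2)cc1 | intermediate
19 | 1-(benzyloxy)-4-ethynylbenzene | C#Cc1ccc(OCc2ccccc2)cc1 | starting material
20 | (Z)-2-[4-(benzyloxy)phenyl]ethenyl acetate | CC(=O)O/C=C\c1ccc(OCc2ccccc2)cc1 | intermediate
21 | O-methyl oxocarbenium ion of 18 (protonated ortho-quinone methide, not isolated) | c5ccccc5COc1ccc([C@@H]2C[C@@H](c3cc(C=[O+]C)c(O)c(OCc5ccccc5)c3OCc5ccccc5)c3ccc(OCc5ccccc5)c(OCc5ccccc5)c3O2)cc1 | intermediate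
22 | (2R,3R,4R)-7,8-bis(benzyloxy)-2-[4-(benzyloxy)phenyl]-6-{(2S,4R)-7,8-bis(benzyloxy)-2-[4-(benzyloxy)phenyl]chroman-4-yl}-4-methoxychroman-3-yl acetate, all-cis lower ring (key-step product) | c5ccccc5COc1ccc([C@@H]2C[C@@H](c3cc4c(c(OCc5ccccc5)c3OCc5ccccc5)O[C@H](c3ccc(OCc5ccccc5)cc3)[C@H](OC(C)=O)[C@@H]4OC)c3ccc(OCc5ccccc5)c(OCc5ccccc5)c3O2)cc1 | intermediate
23 | cis-fused 3,4-acetoxonium (2-methyl-1,3-dioxolan-2-ylium) ion on the aryl face of the lower ring (not isolated) | c5ccccc5COc1ccc([C@@H]2C[C@@H](c3cc4c(c(OCc5ccccc5)c3OCc5ccccc5)O[C@H](c3ccc(OCc5ccccc5)cc3)[C@H](OC(C)=[O+]6)[C@@H]46)c3ccc(OCc5ccccc5)c(OCc5ccccc5)c3O2)cc1 | intermediate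
24 | (2R,3R,4R)-7,8-bis(benzyloxy)-2-[4-(benzyloxy)phenyl]-6-{(2S,4R)-7,8-bis(benzyloxy)-2-[4-(benzyloxy)phenyl]chroman-4-yl}-4-hydroxychroman-3-yl acetate | c5ccccc5COc1ccc([C@@H]2C[C@@H](c3cc4c(c(OCc5ccccc5)c3OCc5ccccc5)O[C@H](c3ccc(OCc5ccccc5)cc3)[C@H](OC(C)=O)[C@@H]4O)c3ccc(OCc5ccccc5)c(OCc5ccccc5)c3O2)cc1 | intermediate
25 | (2R,3R,4R)-7,8-bis(benzyloxy)-2-[4-(benzyloxy)phenyl]-6-{(2S,4R)-7,8-bis(benzyloxy)-2-[4-(benzyloxy)phenyl]chroman-4-yl}chromane-3,4-diol | c5ccccc5COc1ccc([C@@H]2C[C@@H](c3cc4c(c(OCc5ccccc5)c3OCc5ccccc5)O[C@H](c3ccc(OCc5ccccc5)cc3)[C@H](O)[C@@H]4O)c3ccc(OCc5ccccc5)c(OCc5ccccc5)c3O2)cc1 | intermediate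
26 | (2R,3R,4R)-6-[(2S,4S)-7,8-dihydroxy-2-(4-hydroxyphenyl)chroman-4-yl]-2-(4-hydroxyphenyl)chromane-3,4,7,8-tetrol | Oc1ccc([C@@H]2C[C@@H](c3cc4c(c(O)c3O)O[C@H](c3ccc(O)cc3)[C@H](O)[C@@H]4O)c3ccc(O)c(O)c3O2)cc1 | target

Total step count: 16. Longest linear sequence: 14 steps (1, 2, 3, 5–11, 13–16, from pyrogallol).

Steps most likely to fail

1. Step 13 (proposed new method). The stabilised oxocarbenium ion may react too slowly with the weakly nucleophilic enol ester. Ring closure may also become stepwise, with loss of the 2,3-cis relationship and of facial control. The fallback uses known chemistry only, sets out from salicylaldehyde 17 and returns at hydroxy acetate 24. Claisen–Schmidt condensation of 17 with 1-[4-(benzyloxy)phenyl]ethanone (KOH, EtOH/THF) should give the (E)-2-hydroxychalcone F1. Luche reduction (NaBH4, CeCl3·7H2O, MeOH/THF) should give the racemic allylic alcohol F2. Chiral N-triflyl phosphoramide-catalysed intramolecular allylic substitution (ionisation to the 1,3-diarylallyl cation, enantioselective attack of the phenol) should close the pyran ring and set C2(l), giving the (2S)-flav-3-ene F3. Woodward cis-hydroxylation (I2, AgOAc, AcOH; then wet AcOH, AgOAc) should add iodine anti to the C2 aryl group and acetate at benzylic C4 to give the trans iodo acetate F4. Silver-assisted displacement of iodide by the acetate then leads to the same acetoxonium ion 23 on the aryl face, and its hydrolysis gives 24.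

2. Step 5. Aryl transfer from the ortho-benzyloxy boronic acid to rhodium may be slow, protodeboronation may compete, and insertion of the electron-rich coumarin may be sluggish. The fallback sets out from coumarin 7 and boronic acid 5 and returns at lactone 8. Oxidative Heck coupling (Pd(OAc)2, 1,10-phenanthroline, O2, DMF, 80 °C) should give the achiral 4-arylcoumarin, 7,8-bis(benzyloxy)-4-[2,3,4-tris(benzyloxy)-5-bromophenyl]-2H-chromen-2-one F5. Copper hydride-catalysed asymmetric conjugate reduction (Cu(OAc)2, the DTBM-Segphos enantiomer that gives the 4R lactone, diethoxymethylsilane, t-BuOH, toluene) then sets C4(u) by hydride delivery and gives 8.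

3. Step 8. Facial selectivity at the chroman-2-yl oxocarbenium ion may be incomplete (2,4-cis contaminant), or the ion may lose a proton to the 4H-chromene. The fallback sets out from lactone 8 and returns at flavan 14 with C2(u) under reagent control. Aminolysis with MeNH(OMe)·HCl/AlMe3 (CH2Cl2) should open the lactone to the Weinreb amide phenol F6. Addition of excess Grignard reagent 12 (THF, 0 °C) should give the aryl ketone F7. Corey–Bakshi–Shibata reduction ((S)-Me-CBS, BH3·SMe2) should give the (1R)-carbinol F8. Mitsunobu cyclisation (PPh3, DIAD, THF, 0 °C) closes the pyran ring with inversion at the carbinol carbon to give the 2,4-trans flavan 14.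

Further compounds

F1 | step 13 | (E)-3-[3,4-bis(benzyloxy)-5-Fl-2-hydroxyphenyl]-1-[4-(benzyloxy)phenyl]prop-2-en-1-one | c5ccccc5COc1ccc([C@@H]2C[C@@H](c3cc(/C=C/C(=O)c6ccc(OCc5ccccc5)cc6)c(O)c(OCc5ccccc5)c3OCc5ccccc5)c3ccc(OCc5ccccc5)c(OCc5ccccc5)c3O2)cc1
F2 | step 13 | (E)-3-[3,4-bis(benzyloxy)-5-Fl-2-hydroxyphenyl]-1-[4-(benzyloxy)phenyl]prop-2-en-1-ol, racemic at the carbinol | c5ccccc5COc1ccc([C@@H]2C[C@@H](c3cc(/C=C/C(O)c6ccc(OCc5ccccc5)cc6)c(O)c(OCc5ccccc5)c3OCc5ccccc5)c3ccc(OCc5ccccc5)c(OCc5ccccc5)c3O2)cc1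
F3 | step 13 | (2S)-7,8-bis(benzyloxy)-2-[4-(benzyloxy)phenyl]-6-Fl-2H-chromene (flav-3-ene) | c5ccccc5COc1ccc([C@@H]2C[C@@H](c3cc4c(c(OCc5ccccc5)c3OCc5ccccc5)O[C@H](c3ccc(OCc5ccccc5)cc3)C=C4)c3ccc(OCc5ccccc5)c(OCc5ccccc5)c3O2)cc1
F4 | step 13 | 7,8-bis(benzyloxy)-2-[4-(benzyloxy)phenyl]-6-Fl-3-iodochroman-4-yl acetate, iodine anti and acetate syn to the C2 aryl group | c5ccccc5COc1ccc([C@@H]2C[C@@H](c3cc4c(c(OCc5ccccc5)c3OCc5ccccc5)O[C@H](c3ccc(OCc5ccccc5)cc3)[C@@H](I)[C@@H]4OC(C)=O)c3ccc(OCc5ccccc5)c(OCc5ccccc5)c3O2)cc1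
F5 | step 5 | 7,8-bis(benzyloxy)-4-[2,3,4-tris(benzyloxy)-5-bromophenyl]-2H-chromen-2-one | O=c1cc(-c2cc(Br)c(OCc3ccccc3)c(OCc3ccccc3)c2OCc3ccccc3)c4ccc(OCc3ccccc3)c(OCc3ccccc3)c4o1
F6 | step 8 | (3R)-3-[3,4-bis(benzyloxy)-2-hydroxyphenyl]-3-[2,3,4-tris(benzyloxy)-5-bromophenyl]-N-methoxy-N-methylpropanamide | CON(C)C(=O)C[C@@H](c2cc(Br)c(OCc3ccccc3)c(OCc3ccccc3)c2OCc3ccccc3)c4ccc(OCc3ccccc3)c(OCc3ccccc3)c4O
F7 | step 8 | (3R)-3-[3,4-bis(benzyloxy)-2-hydroxyphenyl]-1-[4-(benzyloxy)phenyl]-3-[2,3,4-tris(benzyloxy)-5-bromophenyl]propan-1-one | O=C(C[C@@H](c2cc(Br)c(OCc3ccccc3)c(OCc3ccccc3)c2OCc3ccccc3)c4ccc(OCc3ccccc3)c(OCc3ccccc3)c4O)c6ccc(OCc3ccccc3)cc6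
F8 | step 8 | (1R,3R)-3-[3,4-bis(benzyloxy)-2-hydroxyphenyl]-1-[4-(benzyloxy)phenyl]-3-[2,3,4-tris(benzyloxy)-5-bromophenyl]propan-1-ol | c5ccccc5COc1ccc([C@H](O)C[C@@H](c3cc(Br)c(OCc5ccccc5)c(OCc5ccccc5)c3OCc5ccccc5)c3ccc(OCc5ccccc5)c(OCc5ccccc5)c3O)cc1
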